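Hold your hunch that theta, with the richest charge of free monomer, must lead at 15 min against one quick number.

| flask | free monomer | protic impurity | pre-initiator | remark | time |
|---|---|---|---|---|---|
| teal | 0.85 M | 0.50 M | 0.3 mol% | run made earlier |  |
| amber | 2.9 M | 0.50 M | 0.3 mol% | run made earlier |  |
| grey | 1 M | 0.50 M | 0.2 mol% | run made earlier |  |
| beta | 1.0 M | 0.300 M | 0.6 mol% |  | 15 min |
| theta | 2.0 M | 0.500 M | 0.08 mol% |  | 15 min |
| delta | 1.0 M | 0.500 M | 0.3 mol% |  | 15 min |
| alpha | 0.60 M | 0.500 M | 0.2 mol% |  | 15 min |

| run | time / min | monomer in chains / % | free monomer / % |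
|---|---|---|---|
| teal | 1.00 | 0 | 76.6 |
| teal | 2.50 | 1.1 | 58.0 |
| teal | 5.00 | 4.8 | 44.3 |
| teal | 8.00 | 10.8 | 34.1 |
| teal | 10.0 | 15.6 | 28.2 |
| amber | 1.00 | 0.8 | 84.6 |
| amber | 2.50 | 12.7 | 70.4 |
| amber | 5.00 | 43.8 | 38.4 |
| amber | 8.00 | 69.8 | 12.8 |
| amber | 10.0 | 76.0 | 5.4 |
| grey | 0.833 | 0.2 | 79.6 |
| grey | 1.50 | 0.2 | 70.6 |
| grey | 3.00 | 1.8 | 58.2 |
| grey | 6.00 | 6.8 | 45.9 |
| grey | 10.0 | 17.1 | 34.0 |

(scatter of a reading: 0.5 percentage points)

- a species is counted by the free monomer in it: one homo dimer counts as two
- what was read earlier has a scatter of 0.5 percentage points, one standard deviation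
- what may be going on: free monomer + initiator -> living end + monomer in chains; free monomer + living end -> monomer in chains + living end; pre-initiator -> initiator; 2 free monomer -> homo dimer; protic impurity + free monomer -> quenched substrate
- no earlier run changes the charge of protic impurity; that part of a forecast is a guess

* the flasks put in order of amount of monomer in chains, in percent of the free monomer charged, best first, at 15 min (beta / theta / delta / alpha)
* the same order at 2.0 h (beta / theta / delta / alpha)
* the amount of monomer in chains, in percent of the free monomer charged of the flask you put first, at 15 min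
* the amount of monomer in chains, in percent of the free monomer charged of the flask you put last, at 15 min

The number comes from the earlier runs. Free monomer found neither free nor in chains at the last reading comes to 0.478 M in teal, 0.489 M in grey and 0.539 M in amber. The charge of free monomer ranged from 0.85 M to 2.9 M, but each run held 0.50 M of protic impurity. So count that loss as one for one and use it as the zero of your scale.

In beta, c(protic impurity)/c(free monomer) is 0.300, so 70.0% stays for chains. That is the one-for-one share, one minus that ratio as charged. In beta, protic impurity is the limiting reagent of the quench, 0.300 M against 1.0 M. That charge lies outside the runs, though, since none of them changes it, so this part of the reckoning is a guess. The same reckoning gives theta 75.0%, delta 50.0% and alpha 16.7%, so at 2.0 h I expect theta, beta, delta, alpha.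

At 15 min your hunch meets the start-up of the chains: amber reads 0.8% in chains at 1.00 min, so growth has to wait for initiator. Beta charges 0.00600 M of pre-initiator against 0.00160 M in theta, 3.75 times as much, and gives up 5 percentage points of share. So I commit to beta, theta, delta, alpha at 15 min, with beta below 70.0%.

The forecast gives beta > theta > delta > alpha at 15 min and theta > beta > delta > alpha at 2.0 h, with 64% first and 7% last, holding that “the protic impurity eats monomer one-for-one”.

The flasks stand beta > theta > delta > alpha at 15 min and theta > beta > delta > alpha at 2.0 h, with 63.9% in beta and 7.86% in alpha. Beta still holds 6.07% free monomer at 15.0 min, and its gap to the one-for-one share is 6.1 points; at 120 min beta reads 69.9%.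

    free monomer + initiator → living end + monomer in chains (k = 0.00445 M⁻¹ s⁻¹)
    free monomer + living end → monomer in chains + living end, rate k2*[living end]*[free monomer] (k = 1.31 M⁻¹ s⁻¹)
    pre-initiator → initiator (k = 0.00381 s⁻¹)
    2 free monomer → homo dimer (k = 9.84 × 10⁻⁶ M⁻¹ s⁻¹)
    protic impurity + free monomer → quenched substrate (k = 0.0116 M⁻¹ s⁻¹)

Take a neighbour of alpha with 2.4 M of free monomer and 0.208 equiv of protic impurity: its one-for-one share is 79.2%. That flask reads 73.8% in chains at 15.0 min, with 4.42% free monomer left.

All runs are simulated for substances that don't exist; scatter was added.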